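**Retrosynthetic overview**

1. Target 20 ← heptamethyl ether 19 (BBr3) ← 6H-benzo[c]chromene 17, by reductive cleavage of the benzylic C9'–O bond.
2. 17 ← 2-arylphenol 13 + keto aldehyde 14 (oxa-Pictet–Spengler). Ring A carries its chain at position 1, oxygens at positions 3 and 4 and the biaryl bond at position 5; ring B carries the biaryl bond at position 1, the chain carbon C9' at position 2 and oxygens at positions 4 and 5. The 4-hydroxyl of ring A and C9' therefore both flank the biaryl bond, so O, C9', carbons 2 and 1 of ring B and carbons 5 and 4 of ring A can be tied into a temporary six-membered pyran. Its closure makes the bond from ring B to C9', and its opening returns the hydroxyl.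
3. 13 ← bromophenol 11 + boronic acid 12 (Suzuki, biaryl bond); 11 ← eugenol 8 + alkenyl ketone 7 (cross-metathesis, hydrogenation, bromination ortho to the hydroxyl).
4. 14 ← the same alkenyl ketone 7 (linear hydroformylation); 7 ← Weinreb amide 3 of acid 1 + 2,6-dimethoxyphenyllithium 5.
5. All four benzene rings are bought; the only ring formed is the pyran (step 8), and it is opened again in step 9.

Key step: step 8

Remark: the target has no stereocentre. Its biaryl axis carries only two ortho substituents (the hydroxyl at position 4 of ring A and the chain at position 2 of ring B), so it is taken to rotate freely and no configuration has to be set. C9' of chromene 17 is racemic and becomes CH2 in step 9.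

**Route**

Step 1
Reactants: 1 oct-7-enoic acid
Product: 3 N-methoxy-N-methyloct-7-enamide, via acyl imidazole 2 (not isolated)
Conditions: 1,1'-carbonyldiimidazole (1.1 equiv), CH2Cl2, rt; then MeNHOMe·HCl (1.2 equiv), rt
Reagents that add atoms: N,O-dimethylhydroxylamine hydrochloride (CNOC.Cl)
Why: Activation of the acid as its acyl imidazole and aminolysis is a standard Weinreb amide synthesis that leaves the terminal alkene untouched.

Step 2
Reactants: 3 N-methoxy-N-methyloct-7-enamide; 4 1,3-dimethoxybenzene
Product: 7 1-(2,6-dimethoxyphenyl)oct-7-en-1-one, via 2,6-dimethoxyphenyllithium 5 (not isolated), via lithium adduct 6 (not isolated)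
Conditions: 4 (1.6 equiv), n-BuLi (1.5 equiv), THF, 0 °C → rt; then 3, −78 → 0 °C; 1 M HCl; run on a scale that supplies both step 3 and step 7
Reagents that add atoms: none
Why: Directed ortho-lithiation of 4 between its two methoxy groups gives the aryllithium, which adds once to the amide because the chelated tetrahedral adduct 6 persists until the acidic quench (Weinreb ketone synthesis).

Step 3
Reactants: 7 1-(2,6-dimethoxyphenyl)oct-7-en-1-one; 8 eugenol (4-allyl-2-methoxyphenol)
Product: 9 (E/Z)-1-(2,6-dimethoxyphenyl)-9-(4-hydroxy-3-methoxyphenyl)non-7-en-1-one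
Conditions: 8 (3 equiv), second-generation Hoveyda–Grubbs catalyst RuCl2(H2IMes)(=CH-C6H4-2-O-i-Pr) (3 mol%), 1,4-benzoquinone (10 mol%), CH2Cl2, 40 °C
Reagents that add atoms: none
Why: Olefin cross-metathesis of two unhindered terminal alkenes is driven by loss of ethylene and by the excess of the cheap partner, benzoquinone suppresses isomerisation of the allyl group, and the alkene geometry is irrelevant because the double bond is hydrogenated next.

Step 4
Reactants: 9 (E/Z)-1-(2,6-dimethoxyphenyl)-9-(4-hydroxy-3-methoxyphenyl)non-7-en-1-one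
Product: 10 1-(2,6-dimethoxyphenyl)-9-(4-hydroxy-3-methoxyphenyl)nonan-1-one
Conditions: H2 (1 atm), 10% Pd/C, EtOAc, rt
Reagents that add atoms: none
Why: Catalytic hydrogenation of a 1,2-disubstituted alkene is fast under neutral conditions, whereas the twisted, doubly ortho-substituted aryl ketone and the arenes should not be reduced.

Step 5
Reactants: 10 1-(2,6-dimethoxyphenyl)-9-(4-hydroxy-3-methoxyphenyl)nonan-1-one
Product: 11 9-(3-bromo-4-hydroxy-5-methoxyphenyl)-1-(2,6-dimethoxyphenyl)nonan-1-one
Conditions: NBS (1.0 equiv), i-Pr2NH (10 mol%), CH2Cl2, −20 → 0 °C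
Reagents that add atoms: N-bromosuccinimide (O=C1CCC(=O)N1Br)
Why: Amine-catalysed electrophilic bromination of phenols goes ortho to the hydroxyl, position 5 of ring A is the only free ortho or para position of the phenol, and the dimethoxyphenyl ketone ring, which has no free hydroxyl, should react much more slowly with one equivalent of NBS in CH2Cl2 at low temperature.

Step 6
Reactants: 11 9-(3-bromo-4-hydroxy-5-methoxyphenyl)-1-(2,6-dimethoxyphenyl)nonan-1-one; 12 3,4-dimethoxyphenylboronic acid
Product: 13 9-[3-(3,4-dimethoxyphenyl)-4-hydroxy-5-methoxyphenyl]-1-(2,6-dimethoxyphenyl)nonan-1-one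
Conditions: 12 (1.5 equiv), Pd(OAc)2 (3 mol%), SPhos (6 mol%), K3PO4 (3 equiv), toluene–H2O (10:1), 90 °C
Reagents that add atoms: none
Why: Suzuki–Miyaura coupling with an SPhos-ligated palladium catalyst tolerates electron-rich ortho-bromophenols, free hydroxyls and ketones, and forms the biaryl bond between position 5 of ring A and position 1 of ring B.

Step 7
Reactants: 7 1-(2,6-dimethoxyphenyl)oct-7-en-1-one
Product: 14 9-(2,6-dimethoxyphenyl)-9-oxononanal
Conditions: Rh(acac)(CO)2 (1 mol%), Xantphos (4 mol%), CO/H2 (1:1, 10 bar), toluene, 80 °C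
Reagents that add atoms: carbon monoxide ([C-]#[O+])
Why: Rhodium-catalysed hydroformylation with the wide-bite-angle diphosphine Xantphos places the formyl group on the terminal carbon of a monosubstituted alkene, which extends the eight-carbon chain of 7 to the nine-carbon keto aldehyde in one step, while the remote, shielded aryl ketone is inert and the aldehyde is not hydrogenated under these conditions.

Step 8
Reactants: 13 9-[3-(3,4-dimethoxyphenyl)-4-hydroxy-5-methoxyphenyl]-1-(2,6-dimethoxyphenyl)nonan-1-one; 14 9-(2,6-dimethoxyphenyl)-9-oxononanal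
Product: 17 racemic 1-(2,6-dimethoxyphenyl)-9-{6-[8-(2,6-dimethoxyphenyl)-8-oxooctyl]-4,8,9-trimethoxy-6H-benzo[c]chromen-2-yl}nonan-1-one, via hemiacetal 15 (not isolated), via aryloxycarbenium ion 16 (not isolated)
Conditions: 14 (1.3 equiv), CF3CO2H (10 equiv), 4 Å molecular sieves, CH2Cl2, 0 °C → rt
Reagents that add atoms: none
Why: The 4-hydroxyl of ring A adds to the aldehyde to give hemiacetal 15, which loses water under acid to aryloxycarbenium ion 16; position 2 of ring B attacks its carbon in an intramolecular Friedel–Crafts substitution and rearomatisation gives the chromene (C-hydroxyalkylation of ring B first and closure through oxygen second would converge on the same product). The closest known reaction type is the oxa-Pictet–Spengler condensation of 2-arylphenols with aldehydes to 6-substituted 6H-benzo[c]chromenes. The six-membered pyran (O, C9', carbons 2 and 1 of ring B, carbons 5 and 4 of ring A) closes by 6-endo-trig attack of the arene on the C=O+ bond, as in a Pictet–Spengler cyclisation. The new stereocentre C9' has no controlling element, should form as a racemate, and becomes CH2 in step 9. Site selectivity on ring B is needed and is secured because position 2 is para to the 5-methoxy group and unhindered, whereas position 6 is only ortho-activated and wedged between the biaryl bond and that methoxy group. The aldehyde should react in preference to the two ketones, which are shielded by two ortho methoxy groups each, and the tether should favour ring closure over intermolecular alkylation of the other arenes.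

Step 9
Reactants: 17 racemic 1-(2,6-dimethoxyphenyl)-9-{6-[8-(2,6-dimethoxyphenyl)-8-oxooctyl]-4,8,9-trimethoxy-6H-benzo[c]chromen-2-yl}nonan-1-one
Product: 19 9-[3-{2-[9-(2,6-dimethoxyphenyl)-9-oxononyl]-4,5-dimethoxyphenyl}-4-hydroxy-5-methoxyphenyl]-1-(2,6-dimethoxyphenyl)nonan-1-one, via benzylic cation 18 (not isolated)
Conditions: Et3SiH (5 equiv), CF3CO2H–CH2Cl2 (1:2), 0 °C → rt, stopped as soon as 17 is consumed
Reagents that add atoms: none
Why: Ionic hydrogenation in which protonation of the pyran oxygen and ionisation of the C9'–O bond give a secondary benzylic cation stabilised by the para 5-methoxy group of ring B, which takes hydride from the excess Et3SiH and frees the 4-hydroxyl of ring A, while the two ketones, twisted out of conjugation and flanked by ortho methoxy groups, should accept hydride much more slowly under a protic acid that activates carbonyls only weakly.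

Step 10
Reactants: 19 9-[3-{2-[9-(2,6-dimethoxyphenyl)-9-oxononyl]-4,5-dimethoxyphenyl}-4-hydroxy-5-methoxyphenyl]-1-(2,6-dimethoxyphenyl)nonan-1-one
Product: 20 9-[3-{2-[9-(2,6-dihydroxyphenyl)-9-oxononyl]-4,5-dihydroxyphenyl}-4,5-dihydroxyphenyl]-1-(2,6-dihydroxyphenyl)nonan-1-one (CNP0305015.0)
Conditions: BBr3 (16 equiv), CH2Cl2, −78 °C → rt; MeOH then H2O, 0 °C, under Ar
Reagents that add atoms: none
Why: BBr3 cleavage of aryl methyl ethers, in which bromide attacks each O-methyl carbon of the boron-complexed ether (the ketone-flanking methoxy groups helped by chelation to the carbonyl), should remove all seven methyl groups, and hydrolytic work-up releases the phenols without touching the ketones or the chains.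

**Compound list**

1 | oct-7-enoic acid | C=CCCCCCC(=O)O | starting material
2 | 1-(1H-imidazol-1-yl)oct-7-en-1-one (acyl imidazole) | C=CCCCCCC(=O)n1ccnc1 | intermediate (not isolated)
3 | N-methoxy-N-methyloct-7-enamide | C=CCCCCCC(=O)N(C)OC | intermediate
4 | 1,3-dimethoxybenzene | COc1cccc(OC)c1 | starting material
5 | 2,6-dimethoxyphenyllithium | [Li]c1c(OC)cccc1OC | intermediate (not isolated)
6 | lithium 1-(2,6-dimethoxyphenyl)-1-[methoxy(methyl)amino]oct-7-en-1-olate (lithium adduct) | C=CCCCCCC(O[Li])(N(C)OC)c1c(OC)cccc1OC | intermediate (not isolated)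
7 | 1-(2,6-dimethoxyphenyl)oct-7-en-1-one | C=CCCCCCC(=O)c1c(OC)cccc1OC | intermediate
8 | eugenol (4-allyl-2-methoxyphenol) | C=CCc1ccc(O)c(OC)c1 | starting material
9 | (E/Z)-1-(2,6-dimethoxyphenyl)-9-(4-hydroxy-3-methoxyphenyl)non-7-en-1-one (E isomer drawn, Z isomer carried along) | COc1cccc(OC)c1C(=O)CCCCC/C=C/Cc1ccc(O)c(OC)c1 | intermediate
10 | 1-(2,6-dimethoxyphenyl)-9-(4-hydroxy-3-methoxyphenyl)nonan-1-one | COc1cccc(OC)c1C(=O)CCCCCCCCc1ccc(O)c(OC)c1 | intermediate
11 | 9-(3-bromo-4-hydroxy-5-methoxyphenyl)-1-(2,6-dimethoxyphenyl)nonan-1-one | COc1cccc(OC)c1C(=O)CCCCCCCCc1cc(Br)c(O)c(OC)c1 | intermediate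
12 | 3,4-dimethoxyphenylboronic acid | COc1ccc(B(O)O)cc1OC | starting material
13 | 9-[3-(3,4-dimethoxyphenyl)-4-hydroxy-5-methoxyphenyl]-1-(2,6-dimethoxyphenyl)nonan-1-one | COc1cccc(OC)c1C(=O)CCCCCCCCc1cc(OC)c(O)c(-c2ccc(OC)c(OC)c2)c1 | intermediate
14 | 9-(2,6-dimethoxyphenyl)-9-oxononanal | COc1cccc(OC)c1C(=O)CCCCCCCC=O | intermediate
15 | 9-[3-(3,4-dimethoxyphenyl)-4-{[9-(2,6-dimethoxyphenyl)-1-hydroxy-9-oxononyl]oxy}-5-methoxyphenyl]-1-(2,6-dimethoxyphenyl)nonan-1-one (hemiacetal, racemic) | COc1cccc(OC)c1C(=O)CCCCCCCCc1cc(OC)c(OC(O)CCCCCCCC(=O)c2c(OC)cccc2OC)c(-c2ccc(OC)c(OC)c2)c1 | intermediate (not isolated)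
16 | aryloxycarbenium ion from 15 by loss of water, as its trifluoroacetate | COc1cccc(OC)c1C(=O)CCCCCCCCc1cc(OC)c([O+]=CCCCCCCCC(=O)c2c(OC)cccc2OC)c(-c2ccc(OC)c(OC)c2)c1.[O-]C(=O)C(F)(F)F | intermediate (not isolated)
17 | racemic 1-(2,6-dimethoxyphenyl)-9-{6-[8-(2,6-dimethoxyphenyl)-8-oxooctyl]-4,8,9-trimethoxy-6H-benzo[c]chromen-2-yl}nonan-1-one | COc1cccc(OC)c1C(=O)CCCCCCCCc1cc(OC)c2OC(CCCCCCCC(=O)c3c(OC)cccc3OC)c3cc(OC)c(OC)cc3-c2c1 | intermediate
18 | ring-opened benzylic cation at C9', as its trifluoroacetate | COc1cccc(OC)c1C(=O)CCCCCCCCc1cc(OC)c(O)c(-c2cc(OC)c(OC)cc2[CH+]CCCCCCCC(=O)c2c(OC)cccc2OC)c1.[O-]C(=O)C(F)(F)F | intermediate (not isolated)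
19 | 9-[3-{2-[9-(2,6-dimethoxyphenyl)-9-oxononyl]-4,5-dimethoxyphenyl}-4-hydroxy-5-methoxyphenyl]-1-(2,6-dimethoxyphenyl)nonan-1-one | COc1cccc(OC)c1C(=O)CCCCCCCCc1cc(OC)c(O)c(-c2cc(OC)c(OC)cc2CCCCCCCCC(=O)c2c(OC)cccc2OC)c1 | intermediate
20 | 9-[3-{2-[9-(2,6-dihydroxyphenyl)-9-oxononyl]-4,5-dihydroxyphenyl}-4,5-dihydroxyphenyl]-1-(2,6-dihydroxyphenyl)nonan-1-one | O=C(CCCCCCCCc1cc(O)c(O)c(-c2cc(O)c(O)cc2CCCCCCCCC(=O)c2c(O)cccc2O)c1)c1c(O)cccc1O | target

**Step count and risks**

Total steps: 10. Longest linear sequence: 9 (steps 1–6, then 8–10); the aldehyde branch is step 7 alone and starts from the shared ketone 7.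

Steps most likely to fail:

1. Step 8 (key step).
   - What may go wrong: the enolisable aldehyde may self-condense under acid faster than the hindered phenol traps it. The oxocarbenium ion may alkylate another arene intermolecularly. The acid may re-ionise the new C9'–O bond, and the cation may then be captured irreversibly by position 6 of ring A in a five-membered ring closure.
   - Fallback: the chain is placed on ring B before the biaryl bond is made. It sets out from amide 3 and comes back to the route at 19, so steps 8 and 9 are both bypassed. Cross-metathesis of 3 with commercial methyl eugenol (4-allyl-1,2-dimethoxybenzene, C=CCc1ccc(OC)c(OC)c1) under the conditions of step 3 should give (E/Z)-9-(3,4-dimethoxyphenyl)-N-methoxy-N-methylnon-7-enamide F1. Hydrogenation (H2, 10% Pd/C, EtOAc) should give 9-(3,4-dimethoxyphenyl)-N-methoxy-N-methylnonanamide F2. NBS in MeCN should brominate the veratrole ring, here the only arene present, para to a methoxy group and ortho to the chain, giving 9-(2-bromo-4,5-dimethoxyphenyl)-N-methoxy-N-methylnonanamide F3. Addition of aryllithium 5, generated as in step 2 (THF, −78 → 0 °C), passes through lithium 9-(2-bromo-4,5-dimethoxyphenyl)-1-(2,6-dimethoxyphenyl)-1-[methoxy(methyl)amino]nonan-1-olate F4. Bromine–lithium exchange with the aryl bromide would be uphill, because 5 is stabilised by its two flanking methoxy groups. The acidic quench gives 9-(2-bromo-4,5-dimethoxyphenyl)-1-(2,6-dimethoxyphenyl)nonan-1-one F5. Miyaura borylation (B2pin2, Pd(dppf)Cl2, KOAc, dioxane, 90 °C) should give 1-(2,6-dimethoxyphenyl)-9-[4,5-dimethoxy-2-(4,4,5,5-tetramethyl-1,3,2-dioxaborolan-2-yl)phenyl]nonan-1-one F6. Suzuki coupling of F6 with bromophenol 11 (Pd(OAc)2, SPhos, K3PO4, toluene–H2O, 100 °C) then forms the biaryl bond with the chain already at position 2 of ring B and gives 19.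

2. Step 9.
   - What may go wrong: hydride transfer to the two ketone carbonyls may compete with ionisation of a C–O bond that is held close to the plane of ring B. The ring-opened cation 18 may also be intercepted by position 6 of ring A before hydride arrives.
   - Fallback: ionisation and reduction are separated. It sets out from 17 and comes back at 19. Treatment of 17 with thiophenol (20 equiv) in CF3CO2H–CH2Cl2 at 0 °C, with no hydride donor present, should open the ring by sulfur capture of cation 18 to give racemic 9-[3-{2-[9-(2,6-dimethoxyphenyl)-9-oxo-1-(phenylsulfanyl)nonyl]-4,5-dimethoxyphenyl}-4-hydroxy-5-methoxyphenyl]-1-(2,6-dimethoxyphenyl)nonan-1-one F7. Radical desulfurisation of the benzylic C–S bond with Bu3SnH and AIBN in toluene at 80 °C, to which ketones are inert, should then give 19.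

3. Step 5.
   - What may go wrong: chemoselectivity or site selectivity of the bromination may be lost, through attack on the dimethoxyphenyl ketone ring, attack at position 6 of ring A para to the methoxy group, or double bromination.
   - Fallback: the chain is carried as its Weinreb amide through the bromination, so that ring A is the only electron-rich ring present. It sets out from amide 3 and eugenol 8 and comes back at 13. Cross-metathesis as in step 3 should give (E/Z)-9-(4-hydroxy-3-methoxyphenyl)-N-methoxy-N-methylnon-7-enamide F8, and hydrogenation should give 9-(4-hydroxy-3-methoxyphenyl)-N-methoxy-N-methylnonanamide F9. NBS with catalytic i-Pr2NH should give 9-(3-bromo-4-hydroxy-5-methoxyphenyl)-N-methoxy-N-methylnonanamide F10, and Suzuki coupling with 12 as in step 6 should give 9-[3-(3,4-dimethoxyphenyl)-4-hydroxy-5-methoxyphenyl]-N-methoxy-N-methylnonanamide F11. Addition of aryllithium 5, generated as in step 2 (3 equiv, the first consumed by the phenol; THF, −78 → 0 °C), passes through the dilithium adduct of the biaryl amide F12, and the acidic quench gives 13.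

**Further compounds**

F1 | step 8 | (E/Z)-9-(3,4-dimethoxyphenyl)-N-methoxy-N-methylnon-7-enamide (E isomer drawn) | CON(C)C(=O)CCCCC/C=C/Cc1ccc(OC)c(OC)c1
F2 | step 8 | 9-(3,4-dimethoxyphenyl)-N-methoxy-N-methylnonanamide | CON(C)C(=O)CCCCCCCCc1ccc(OC)c(OC)c1
F3 | step 8 | 9-(2-bromo-4,5-dimethoxyphenyl)-N-methoxy-N-methylnonanamide | CON(C)C(=O)CCCCCCCCc1cc(OC)c(OC)cc1Br
F4 | step 8 | lithium 9-(2-bromo-4,5-dimethoxyphenyl)-1-(2,6-dimethoxyphenyl)-1-[methoxy(methyl)amino]nonan-1-olate (not isolated) | [Li]OC(CCCCCCCCc1cc(OC)c(OC)cc1Br)(N(C)OC)c1c(OC)cccc1OC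
F5 | step 8 | 9-(2-bromo-4,5-dimethoxyphenyl)-1-(2,6-dimethoxyphenyl)nonan-1-one | COc1cccc(OC)c1C(=O)CCCCCCCCc1cc(OC)c(OC)cc1Br
F6 | step 8 | 1-(2,6-dimethoxyphenyl)-9-[4,5-dimethoxy-2-(4,4,5,5-tetramethyl-1,3,2-dioxaborolan-2-yl)phenyl]nonan-1-one | COc1cccc(OC)c1C(=O)CCCCCCCCc1cc(OC)c(OC)cc1B1OC(C)(C)C(C)(C)O1
F7 | step 9 | racemic 9-[3-{2-[9-(2,6-dimethoxyphenyl)-9-oxo-1-(phenylsulfanyl)nonyl]-4,5-dimethoxyphenyl}-4-hydroxy-5-methoxyphenyl]-1-(2,6-dimethoxyphenyl)nonan-1-one | COc1cccc(OC)c1C(=O)CCCCCCCCc1cc(OC)c(O)c(-c2cc(OC)c(OC)cc2C(Sc2ccccc2)CCCCCCCC(=O)c2c(OC)cccc2OC)c1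
F8 | step 5 | (E/Z)-9-(4-hydroxy-3-methoxyphenyl)-N-methoxy-N-methylnon-7-enamide (E isomer drawn) | CON(C)C(=O)CCCCC/C=C/Cc1ccc(O)c(OC)c1
F9 | step 5 | 9-(4-hydroxy-3-methoxyphenyl)-N-methoxy-N-methylnonanamide | CON(C)C(=O)CCCCCCCCc1ccc(O)c(OC)c1
F10 | step 5 | 9-(3-bromo-4-hydroxy-5-methoxyphenyl)-N-methoxy-N-methylnonanamide | CON(C)C(=O)CCCCCCCCc1cc(Br)c(O)c(OC)c1
F11 | step 5 | 9-[3-(3,4-dimethoxyphenyl)-4-hydroxy-5-methoxyphenyl]-N-methoxy-N-methylnonanamide | CON(C)C(=O)CCCCCCCCc1cc(OC)c(O)c(-c2ccc(OC)c(OC)c2)c1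
F12 | step 5 | dilithium adduct of the biaryl amide (lithium phenoxide and lithium hemiaminal alkoxide, not isolated) | [Li]Oc1c(OC)cc(CCCCCCCCC(O[Li])(N(C)OC)c2c(OC)cccc2OC)cc1-c1ccc(OC)c(OC)c1
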